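The route rests on the C4a–C5 bond of the cyclopentane ring (C4a, C5, C6, C7, C7a; cyclopenta[c]pyran locants). Its precursor is a monocyclic 3,4-dihydro-2H-pyran that already carries the coumarin at C1, the isovaleryl group at C3 and, on C7a, a (2S)-4-bromobutan-2-yl arm. It is assembled from three fragments by an amine-catalysed hetero-Diels–Alder reaction and a C-arylation. The key step exploits the enol ether double bond C3=C4 of the pyran ring: conjugated with the C3 acyl carbonyl, it makes C4a–H vinylogously acidic, and the dienolate closes the five-membered ring at C4a, cis-fused, in the last step, which also sets the fourth stereocentre.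

Key step: step 9

Assumption: compounds 1, 3 and 8 are taken as catalogue chemicals, and the (S)-diarylprolinol silyl ether is taken to shield the aldehyde enamine with the same facial sense as in its known Michael additions.

Step 1
Reactants: 1 1-(2-hydroxy-6-methylphenyl)ethan-1-one
Product: 2 4-hydroxy-5-methyl-2H-chromen-2-one
Conditions: NaH (3 equiv), (EtO)2CO, toluene, 110 °C; then 2 M HCl
Reagents that add atoms: diethyl carbonate, CCOC(=O)OCC
Why: Claisen-type C-acylation of the ketone enolate by diethyl carbonate and lactonisation onto the phenoxide (the classical 4-hydroxycoumarin synthesis from an o-hydroxyacetophenone) should give the coumarin; no stereocentre is formed.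

Step 2
Reactants: 3 (3R)-5-methoxy-3-methyl-5-oxopentanoic acid (methyl hydrogen (R)-3-methylglutarate)
Product: 5 (4S)-4-methyloxan-2-one, via hydroxy acid 4 (not isolated)
Conditions: NaH (1.0 equiv), THF, 0 °C; LiBH4 (1.5 equiv), 50 °C; then 3 M HCl, rt
Reagents that add atoms: none
Why: LiBH4 reduces the methyl ester but not the sodium carboxylate (chemoselective ester reduction) and acidification lactonises hydroxy acid 4; the stereocentre is not touched, and its descriptor changes from R to S only because the priorities of the two arms are exchanged.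

Step 3
Reactants: 5 (4S)-4-methyloxan-2-one
Product: 6 methyl (3R)-5-bromo-3-methylpentanoate
Conditions: HBr (gas), MeOH, 0 °C → rt
Reagents that add atoms: hydrogen bromide, Br; methanol, CO
Why: Acid-mediated ring opening of the δ-lactone, with bromide displacing the activated primary C–O bond (SN2) and Fischer esterification in methanol, should give the ω-bromo ester; the stereocentre is remote from both reacting carbons.

Step 4
Reactants: 6 methyl (3R)-5-bromo-3-methylpentanoate
Product: 7 (3R)-5-bromo-3-methylpentanal
Conditions: i-Bu2AlH (1.05 equiv), CH2Cl2, −78 °C; aq. potassium sodium tartrate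
Reagents that add atoms: none
Why: Partial ester reduction with i-Bu2AlH stops at the tetrahedral aluminium hemiacetal at −78 °C and releases the aldehyde on work-up; the primary bromide is inert under these conditions.

Step 5
Reactants: 8 N,N′-dimethoxy-N,N′-dimethyloxamide; 9 isobutylmagnesium bromide; 10 isopropenylmagnesium bromide
Product: 13 2,6-dimethylhept-1-ene-3,4-dione, via mono-adduct chelate 11 (not isolated), via bis-adduct chelate 12 (not isolated)
Conditions: 9 (1.0 equiv), THF, −78 → −20 °C; then 10 (1.2 equiv), −20 → 0 °C; inverse quench into cold 1 M HCl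
Reagents that add atoms: none
Why: Double Weinreb ketone synthesis, in which each Grignard reagent adds once to one amide carbonyl and the magnesium chelates 11 and 12 persist until the acidic quench, so neither over-addition nor conjugate addition to the enedione can occur.

Step 6
Reactants: 7 (3R)-5-bromo-3-methylpentanal; 13 2,6-dimethylhept-1-ene-3,4-dione
Product: 14 1-[(3S)-3-[(2S)-4-bromobutan-2-yl]-2-hydroxy-5-methyl-3,4-dihydro-2H-pyran-6-yl]-3-methylbutan-1-one
Conditions: (S)-α,α-diphenylprolinol trimethylsilyl ether (20 mol%), SiO2, CH2Cl2, −15 °C → rt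
Reagents that add atoms: none
Why: Amine-catalysed inverse-electron-demand hetero-Diels–Alder reaction (enamine Michael addition to the methylene terminus of the 1-oxadiene O=C3–C4=C4a, closure of the diketone enol oxygen onto C1, hydrolytic release of the catalyst); the diphenyl(silyloxy)methyl group shields one face of the E-enamine, so C7a is set under catalyst control (3S in pyran numbering), the remote C7 centre exerting little bias and the lactol carbon being inconsequential.

Step 7
Reactants: 14 1-[(3S)-3-[(2S)-4-bromobutan-2-yl]-2-hydroxy-5-methyl-3,4-dihydro-2H-pyran-6-yl]-3-methylbutan-1-one; 2 4-hydroxy-5-methyl-2H-chromen-2-one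
Product: 15 3-[(2R,3S)-3-[(2S)-4-bromobutan-2-yl]-5-methyl-6-(3-methylbutanoyl)-3,4-dihydro-2H-pyran-2-yl]-4-hydroxy-5-methyl-2H-chromen-2-one
Conditions: Sc(OTf)3 (10 mol%), 4 Å MS, MeCN, rt → 40 °C
Reagents that add atoms: none
Why: Lewis-acid-promoted dehydrative Friedel–Crafts-type C-alkylation (C-glycosylation) of the 4-hydroxycoumarin at its C3 by the ionised lactol; the coumarin should end up trans to the C7a side chain (both pseudo-equatorial, 2R) because the C–C bond formation is reversible through ring opening and equilibrates to the more stable epimer.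

Step 8
Reactants: 15 3-[(2R,3S)-3-[(2S)-4-bromobutan-2-yl]-5-methyl-6-(3-methylbutanoyl)-3,4-dihydro-2H-pyran-2-yl]-4-hydroxy-5-methyl-2H-chromen-2-one
Product: 16 3-[(2R,3S)-3-[(2S)-4-bromobutan-2-yl]-5-methyl-6-(3-methylbutanoyl)-3,4-dihydro-2H-pyran-2-yl]-4-methoxy-5-methyl-2H-chromen-2-one
Conditions: Me2SO4 (1.5 equiv), K2CO3 (2 equiv), acetone, rt
Reagents that add atoms: dimethyl sulfate, COS(=O)(=O)OC
Why: O-Methylation of the acidic vinylogous acid with the hard electrophile dimethyl sulfate (Williamson-type alkylation) should favour the 4-methoxycoumarin over the 2-methoxychromone and over C-methylation; no stereocentre is affected.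

Step 9
Reactants: 16 3-[(2R,3S)-3-[(2S)-4-bromobutan-2-yl]-5-methyl-6-(3-methylbutanoyl)-3,4-dihydro-2H-pyran-2-yl]-4-methoxy-5-methyl-2H-chromen-2-one
Product: 18 3-[(1R,4aS,7S,7aR)-4,7-dimethyl-3-(3-methylbutanoyl)-1,4a,5,6,7,7a-hexahydrocyclopenta[c]pyran-1-yl]-4-methoxy-5-methyl-2H-chromen-2-one, via potassium dienolate 17 (not isolated)
Conditions: KOtBu (1.3 equiv), t-BuOH–THF (1:4), 0.01 M, 0 °C → rt
Reagents that add atoms: none
Why: tert-Butoxide reversibly deprotonates 16, and the extended potassium dienolate 17 (O–C=C3–C4=C4a) attacks C5 through its γ-carbon C4a with loss of bromide; the closest known reaction type is the intramolecular γ-alkylation of enone dienolates (vinylogous enolate alkylation) under equilibrating alkoxide conditions. The cyclopentane ring C4a–C5–C6–C7–C7a is closed in the 5-exo-tet mode. The new stereocentre C4a is controlled by C7a: the three-carbon tether hanging from C7a can reach C4a only on its own face of the pyran ring, so the ring fusion should be cis (4aS), and C7, taken from the chiral pool, places its methyl group on the convex face, trans to C1. The step needs C4a selectivity over the α-carbon C3, the enolate oxygen, the isovaleryl α-methylene and E2 loss of HBr; attack by C3 or by oxygen would need a bridged seven-membered or a nine-membered transition state, the isovaleryl enolate can only close a nine-membered ring and should return to 17 by proton exchange in t-BuOH, and high dilution suppresses intermolecular alkylation. C1, C7 and C7a carry no acidic hydrogen and the methyl ether blocks retro-oxa-Michael opening of the pyran ring, so the three existing stereocentres should survive.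

Compound list
1 | 1-(2-hydroxy-6-methylphenyl)ethan-1-one | CC(=O)c1c(C)cccc1O | starting material
2 | 4-hydroxy-5-methyl-2H-chromen-2-one | Cc1cccc2oc(=O)cc(O)c12 | intermediate
3 | (3R)-5-methoxy-3-methyl-5-oxopentanoic acid | COC(=O)C[C@H](C)CC(=O)O | starting material
4 | (3S)-5-hydroxy-3-methylpentanoic acid | OCC[C@H](C)CC(=O)O | intermediate
5 | (4S)-4-methyloxan-2-one | O=C1C[C@@H](C)CCO1 | intermediate
6 | methyl (3R)-5-bromo-3-methylpentanoate | BrCC[C@H](C)CC(=O)OC | intermediate
7 | (3R)-5-bromo-3-methylpentanal | BrCC[C@H](C)CC=O | intermediate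
8 | N,N′-dimethoxy-N,N′-dimethyloxamide | CON(C)C(=O)C(=O)N(C)OC | starting material
9 | isobutylmagnesium bromide | CC(C)C[Mg]Br | starting material
10 | isopropenylmagnesium bromide | CC(=C)[Mg]Br | starting material
11 | 2-(bromomagnesiooxy)-N-methoxy-2-[methoxy(methyl)amino]-N,4-dimethylpentanamide (mono-adduct chelate) | CC(C)CC(O[Mg]Br)(N(C)OC)C(=O)N(C)OC | intermediate
12 | 3,4-bis(bromomagnesiooxy)-3,4-bis[methoxy(methyl)amino]-2,6-dimethylhept-1-ene (bis-adduct chelate) | CC(C)CC(O[Mg]Br)(N(C)OC)C(O[Mg]Br)(N(C)OC)C(C)=C | intermediate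
13 | 2,6-dimethylhept-1-ene-3,4-dione | CC(C)CC(=O)C(=O)C(C)=C | intermediate
14 | 1-[(3S)-3-[(2S)-4-bromobutan-2-yl]-2-hydroxy-5-methyl-3,4-dihydro-2H-pyran-6-yl]-3-methylbutan-1-one (lactol, both C2 epimers) | OC1OC(C(=O)CC(C)C)=C(C)C[C@H]1[C@@H](C)CCBr | intermediate
15 | 3-[(2R,3S)-3-[(2S)-4-bromobutan-2-yl]-5-methyl-6-(3-methylbutanoyl)-3,4-dihydro-2H-pyran-2-yl]-4-hydroxy-5-methyl-2H-chromen-2-one | Oc1c([C@@H]2OC(C(=O)CC(C)C)=C(C)C[C@H]2[C@@H](C)CCBr)c(=O)oc2cccc(C)c12 | intermediate
16 | 3-[(2R,3S)-3-[(2S)-4-bromobutan-2-yl]-5-methyl-6-(3-methylbutanoyl)-3,4-dihydro-2H-pyran-2-yl]-4-methoxy-5-methyl-2H-chromen-2-one | COc1c([C@@H]2OC(C(=O)CC(C)C)=C(C)C[C@H]2[C@@H](C)CCBr)c(=O)oc2cccc(C)c12 | intermediate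
17 | potassium dienolate of 16 (O–C=C3–C4=C4a) | COc1c([C@@H]2OC(=C([O-])CC(C)C)C(C)=C[C@H]2[C@@H](C)CCBr)c(=O)oc2cccc(C)c12.[K+] | intermediate
18 | 3-[(1R,4aS,7S,7aR)-4,7-dimethyl-3-(3-methylbutanoyl)-1,4a,5,6,7,7a-hexahydrocyclopenta[c]pyran-1-yl]-4-methoxy-5-methyl-2H-chromen-2-one | COc1c([C@@H]2OC(C(=O)CC(C)C)=C(C)[C@H]3CC[C@H](C)[C@H]32)c(=O)oc2cccc(C)c12 | target

Total step count: 9. Longest linear sequence: 7 steps (steps 2, 3, 4, 6, 7, 8 and 9, from 3 to 18).

Steps most likely to fail

1. Step 9. What may go wrong: enolisation at the isovaleryl α-methylene instead of at C4a, so that elimination of HBr from the side chain or intermolecular alkylation consumes 16 before the γ-carbon can cyclise. The fallback sets out from 7 and comes back to the route at 18; it removes the competing acidic site by carrying an ester at C3 through the ring closure. Aldehyde 7 and ethyl 3-methyl-2-oxobut-3-enoate F1 (from 10 and diethyl oxalate, THF, −78 °C) are combined under the amine catalysis of step 6 to lactol ester F2. MeOH with pyridinium tosylate gives methyl acetal F3. LiN(i-Pr)2 in THF–DMPU (−78 → 0 °C) deprotonates the γ-position of this α-alkoxy acrylate, which has no other acidic site, and the ester dienolate closes the cyclopentane to bicyclic ester F4. MeNHOMe·HCl with i-PrMgCl gives Weinreb amide F5, and 9 converts it into isovaleryl ketone F6. Sc(OTf)3-catalysed coupling of F6 with 2, the nucleophile entering on the convex face of the bicyclic oxocarbenium ion, gives 4-hydroxycoumarin adduct F7, and methylation as in step 8 gives 18.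

2. Step 6. What may go wrong: slow addition of the hindered enamine to the α-branched vinyl diketone, with loss of catalyst through aza-Michael addition to 13 or N-alkylation by the bromide, and with eroded facial control. The fallback sets out from 7 and comes back to the route at 15; it replaces 13 by the β,γ-unsaturated α-keto ester class, for which this amine-catalysed hetero-Diels–Alder reaction is established. Ethyl 3-methyl-2-oxobut-3-enoate F1 gives lactol ester F2 and then methyl acetal F3 as described above. The ester is then turned into the ketone on the monocyclic acetal: MeNHOMe·HCl with i-PrMgCl gives monocyclic Weinreb amide F8, and 9 gives ketone acetal F9. F9 reacts with 2 under the conditions of step 7, the acetal ionising like the lactol, to give 15.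

3. Step 7. What may go wrong: O-alkylation of the ambident coumarin, acid-induced decomposition of the enol ether lactol, and incomplete equilibration at C1. The fallback sets out from 14 and comes back to the route at 15; it uses a base-mediated Knoevenagel condensation and oxa-Michael closure instead of acid-mediated ionisation. Through its open-chain aldehyde tautomer, 14 condenses with 2 (ethylenediammonium diacetate, MeCN, rt → 50 °C) to alkylidene chromanedione F10. The diketone enol oxygen then adds back to the alkylidene carbon in a reversible 6-exo-trig oxa-Michael addition that should deliver the thermodynamic 2,3-trans pyran 15.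

Further compounds
F1 | step 9 | ethyl 3-methyl-2-oxobut-3-enoate | CCOC(=O)C(=O)C(C)=C
F2 | step 9 | ethyl (3S)-3-[(2S)-4-bromobutan-2-yl]-2-hydroxy-5-methyl-3,4-dihydro-2H-pyran-6-carboxylate | OC1OC(C(=O)OCC)=C(C)C[C@H]1[C@@H](C)CCBr
F3 | step 9 | ethyl (3S)-3-[(2S)-4-bromobutan-2-yl]-2-methoxy-5-methyl-3,4-dihydro-2H-pyran-6-carboxylate | COC1OC(C(=O)OCC)=C(C)C[C@H]1[C@@H](C)CCBr
F4 | step 9 | ethyl (4aS,7S,7aR)-1-methoxy-4,7-dimethyl-1,4a,5,6,7,7a-hexahydrocyclopenta[c]pyran-3-carboxylate | COC1OC(C(=O)OCC)=C(C)[C@H]2CC[C@H](C)[C@H]21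
F5 | step 9 | (4aS,7S,7aR)-N,1-dimethoxy-N,4,7-trimethyl-1,4a,5,6,7,7a-hexahydrocyclopenta[c]pyran-3-carboxamide | COC1OC(C(=O)N(C)OC)=C(C)[C@H]2CC[C@H](C)[C@H]21
F6 | step 9 | 1-[(4aS,7S,7aR)-1-methoxy-4,7-dimethyl-1,4a,5,6,7,7a-hexahydrocyclopenta[c]pyran-3-yl]-3-methylbutan-1-one | COC1OC(C(=O)CC(C)C)=C(C)[C@H]2CC[C@H](C)[C@H]21
F7 | step 9 | 4-hydroxy-3-[(1R,4aS,7S,7aR)-4,7-dimethyl-3-(3-methylbutanoyl)-1,4a,5,6,7,7a-hexahydrocyclopenta[c]pyran-1-yl]-5-methyl-2H-chromen-2-one | Oc1c([C@@H]2OC(C(=O)CC(C)C)=C(C)[C@H]3CC[C@H](C)[C@H]32)c(=O)oc2cccc(C)c12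
F8 | step 6 | (3S)-3-[(2S)-4-bromobutan-2-yl]-N,2-dimethoxy-N,5-dimethyl-3,4-dihydro-2H-pyran-6-carboxamide | COC1OC(C(=O)N(C)OC)=C(C)C[C@H]1[C@@H](C)CCBr
F9 | step 6 | 1-[(3S)-3-[(2S)-4-bromobutan-2-yl]-2-methoxy-5-methyl-3,4-dihydro-2H-pyran-6-yl]-3-methylbutan-1-one | COC1OC(C(=O)CC(C)C)=C(C)C[C@H]1[C@@H](C)CCBr
F10 | step 7 | 3-[(2S)-2-[(2S)-4-bromobutan-2-yl]-4,8-dimethyl-5,6-dioxononylidene]-5-methyl-2H-chromene-2,4(3H)-dione | CC(C)CC(=O)C(=O)C(C)C[C@H](C=C1C(=O)Oc2cccc(C)c2C1=O)[C@@H](C)CCBr
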